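**Retrosynthetic overview**
1. Ring A (the cyclohexene) is numbered here C1 (carbinol carbon), C2 (methyl-bearing alkene carbon), C3 (alkene carbon carrying the two-carbon linker), C4 (quaternary carbon), C5 and C6 (CH2); it is closed last, across C1–C6, and the C1 stereocentre then comes from a CBS reduction of the enone.
2. Enabling feature: C1(OH)–C2(Me)=C3 is an aldol retron and C6 is the end of a two-carbon arm on quaternary C4. C1 can therefore wait as a thiol ester on a C2–C3 aldol adduct while C6 is the terminus of a vinyl group; hydroboration makes C6 a nucleophile, acyl–alkyl coupling closes the ring, and loss of silanol draws the C2=C3 alkene.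
3. The acyclic precursor 28 comes from a thiopropionate aldol on ketone 24, which comes from the alkyllithium of iodide 14 and the quaternary aldehyde 21.
4. Aldehyde 21 (C4 with its methyl and 4-methylpent-3-enyl groups) comes from geraniol by Sharpless epoxidation, a stereospecific epoxide-to-aldehyde 1,2-shift and a Wittig reaction; iodide 14 comes from geranyl bromide.
5. Ring order: the oxepane, then the saturated cyclohexane (both in one diepoxide/enol-silane cascade, step 5), ring A last (step 19).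

Key step: step 19

Assumption: the D-fructose-derived Shi ketone is taken to give the (R)-configured epoxides at both trisubstituted alkenes of 4, as it does with other (E)-trisubstituted olefins, and commercial geranyl bromide and geraniol are used as the pure (E)-isomers.

**Route**

Step 1
Reactants: 1 geranyl bromide; 2 N-methoxy-N-methylacetamide
Product: 4 (4E)-N-methoxy-N,5,9-trimethyldeca-4,8-dienamide, via lithium enolate 3 (not isolated)
Conditions: LiN(iPr)2, THF, −78 °C; then 1, −78 → 0 °C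
Reagents that add atoms: none
Why: Enolate alkylation (SN2 at the primary allylic bromide) should keep the (E)-alkene and install the Weinreb amide needed for the later vinyl ketone.

Step 2
Reactants: 4 (4E)-N-methoxy-N,5,9-trimethyldeca-4,8-dienamide
Product: 5 (4R,5R,8R)-4,5:8,9-diepoxy-N-methoxy-N,5,9-trimethyldecanamide
Conditions: D-fructose-derived Shi ketone (1,2:4,5-di-O-isopropylidene-β-D-erythro-2,3-hexodiulo-2,6-pyranose, 0.6 equiv), Oxone (2KHSO5·KHSO4·K2SO4), K2CO3, Bu4NHSO4, MeCN–CH2(OMe)2–aq. Na2B4O7 buffer, 0 °C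
Reagents that add atoms: potassium peroxymonosulfate (active part of Oxone), [K+].[O-]S(=O)(=O)OO
Why: Shi asymmetric epoxidation should oxidise both electron-rich trisubstituted alkenes from the same enantioface through the spiro dioxirane transition state, setting the three epoxide stereocentres (4R,5R,8R) under catalyst control.

Step 3
Reactants: 5 (4R,5R,8R)-4,5:8,9-diepoxy-N-methoxy-N,5,9-trimethyldecanamide
Product: 6 (6R,7R,10R)-6,7:10,11-diepoxy-7,11-dimethyldodec-1-en-3-one
Conditions: CH2=CHMgBr, THF, −78 → −20 °C; cold aq. NH4Cl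
Reagents that add atoms: vinylmagnesium bromide, C=C[Mg]Br
Why: Weinreb ketone synthesis, in which the chelated tetrahedral adduct stops at mono-addition and the trisubstituted epoxides should be inert to the Grignard reagent at low temperature.

Step 4
Reactants: 6 (6R,7R,10R)-6,7:10,11-diepoxy-7,11-dimethyldodec-1-en-3-one
Product: 7 (4Z,8R,9R,12R)-8,9:12,13-diepoxy-9,13-dimethyl-5-(trimethylsilyloxy)tetradeca-1,4-diene
Conditions: CH2=CHMgBr, CuBr·SMe2 (10 mol %), Me3SiCl, HMPA, THF, −78 °C; then Et3N, pentane, cold aq. NaHCO3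
Reagents that add atoms: vinylmagnesium bromide, C=C[Mg]Br; chlorotrimethylsilane, C[Si](C)(C)Cl
Why: Chlorosilane-accelerated, copper-catalysed conjugate addition to the unhindered vinyl ketone should outrun attack on the trisubstituted epoxides and trap the enolate regiospecifically as the (Z)-silyl enol ether.

Step 5
Reactants: 7 (4Z,8R,9R,12R)-8,9:12,13-diepoxy-9,13-dimethyl-5-(trimethylsilyloxy)tetradeca-1,4-diene
Product: 9 (3R,5aR,6R,9aR)-6-allyl-3-hydroxy-2,2,5a-trimethyloctahydro-2H-1-benzoxepin-7-one (trans-fused), via silyl ether 8 (not isolated)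
Conditions: Me3SiOTf (0.3 equiv), 2,6-di-tert-butyl-4-methylpyridine, CH2Cl2, −78 °C; then K2CO3, MeOH, 0 °C
Reagents that add atoms: none
Why: In this Lewis-acid-initiated epoxide-opening cascade (tandem oxa- and carbacyclisation) silylation of the terminal epoxide lets the internal epoxide oxygen attack its tertiary carbon in the 7-endo mode, and the enol silane then opens the epoxonium ion at its tertiary carbon with inversion through a chair transition state, so that the trans ring fusion, the angular methyl and the secondary carbinol follow from the three epoxide centres, while the allyl group takes the equatorial position (secured by the (Z)-enol geometry and by base equilibration during methanolysis of the silyl ether).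

Step 6
Reactants: 9 (3R,5aR,6R,9aR)-6-allyl-3-hydroxy-2,2,5a-trimethyloctahydro-2H-1-benzoxepin-7-one
Product: 10 (3R,5aR,6R,7S,9aR)-6-allyl-2,2,5a,7-tetramethyldecahydro-1-benzoxepine-3,7-diol
Conditions: MeMgBr (3.5 equiv), THF, −78 → 0 °C; aq. NH4Cl
Reagents that add atoms: methylmagnesium bromide, C[Mg]Br
Why: In this Grignard 1,2-addition the axial angular methyl group 1,3 to the carbonyl blocks axial attack, so methyl should enter equatorially and leave the new tertiary hydroxyl axial, cis to the angular methyl (7S).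

Step 7
Reactants: 10 (3R,5aR,6R,7S,9aR)-6-allyl-2,2,5a,7-tetramethyldecahydro-1-benzoxepine-3,7-diol
Product: 11 (3R,5aR,6R,7S,9aR)-6-allyl-2,2,5a,7-tetramethyl-3,7-bis(triethylsilyloxy)decahydro-1-benzoxepine
Conditions: Et3SiOTf, 2,6-lutidine, CH2Cl2, −78 → 0 °C; aq. NaHCO3
Reagents that add atoms: triethylsilyl trifluoromethanesulfonate, CC[Si](CC)(CC)OS(=O)(=O)C(F)(F)F
Why: Silyl triflate silylation should protect the secondary and the hindered tertiary hydroxyl in one operation for the organolithium chemistry that follows.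

Step 8
Reactants: 11 (3R,5aR,6R,7S,9aR)-6-allyl-2,2,5a,7-tetramethyl-3,7-bis(triethylsilyloxy)decahydro-1-benzoxepine
Product: 13 2-[(3R,5aR,6R,7S,9aR)-2,2,5a,7-tetramethyl-3,7-bis(triethylsilyloxy)decahydro-1-benzoxepin-6-yl]ethanol, via aldehyde 12 (not isolated)
Conditions: O3, CH2Cl2–MeOH, −78 °C; then NaBH4, −78 → 0 °C
Reagents that add atoms: ozone, [O-][O+]=O
Why: Ozonolysis with reductive work-up should cut the only alkene of the molecule to the primary alcohol and so shorten the allyl arm to the two-carbon linker.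

Step 9
Reactants: 13 2-[(3R,5aR,6R,7S,9aR)-2,2,5a,7-tetramethyl-3,7-bis(triethylsilyloxy)decahydro-1-benzoxepin-6-yl]ethanol
Product: 14 (3R,5aR,6R,7S,9aR)-6-(2-iodoethyl)-2,2,5a,7-tetramethyl-3,7-bis(triethylsilyloxy)decahydro-1-benzoxepine
Conditions: I2, PPh3, imidazole, CH2Cl2, 0 °C
Reagents that add atoms: iodine, II
Why: Appel-type iodination should convert the primary alcohol into the iodide by SN2 displacement without touching the silyl ethers.

Step 10
Reactants: 15 geraniol
Product: 16 (2S,3S)-2,3-epoxygeraniol, [(2S,3S)-3-methyl-3-(4-methylpent-3-en-1-yl)oxiran-2-yl]methanol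
Conditions: Ti(OiPr)4 (5 mol %), L-(+)-diethyl tartrate (7 mol %), t-BuOOH, 4 Å molecular sieves, CH2Cl2, −20 °C
Reagents that add atoms: tert-butyl hydroperoxide, CC(C)(C)OO
Why: Sharpless asymmetric epoxidation should deliver oxygen only to the allylic-alcohol alkene and set (2S,3S) through the titanium tartrate complex.

Step 11
Reactants: 16 (2S,3S)-2,3-epoxygeraniol
Product: 17 tert-butyl{[(2S,3S)-3-methyl-3-(4-methylpent-3-en-1-yl)oxiran-2-yl]methoxy}dimethylsilane
Conditions: t-BuMe2SiCl, imidazole, DMF, rt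
Reagents that add atoms: tert-butyldimethylsilyl chloride, CC(C)(C)[Si](C)(C)Cl
Why: Standard silylation gives the epoxy silyl ether that the rearrangement of step 12 needs.

Step 12
Reactants: 17 tert-butyl{[(2S,3S)-3-methyl-3-(4-methylpent-3-en-1-yl)oxiran-2-yl]methoxy}dimethylsilane
Product: 18 (2S)-2-[(tert-butyldimethylsilyloxy)methyl]-2,6-dimethylhept-5-enal
Conditions: MeAl(OAr)2 (Ar = 4-bromo-2,6-di-tert-butylphenyl, 2 equiv), CH2Cl2, −78 °C
Reagents that add atoms: none
Why: In this organoaluminium-promoted epoxy silyl ether to β-siloxy aldehyde rearrangement (semipinacol-type 1,2-shift) the bulky Lewis acid opens the epoxide at its tertiary carbon and the siloxymethyl group migrates anti to the leaving oxygen, so the epoxide chirality should be carried with inversion into the all-carbon quaternary centre (2S).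

Step 13
Reactants: 18 (2S)-2-[(tert-butyldimethylsilyloxy)methyl]-2,6-dimethylhept-5-enal
Product: 19 tert-butyl{[(2R)-2-ethenyl-2,6-dimethylhept-5-en-1-yl]oxy}dimethylsilane
Conditions: Ph3PCH3Br, KN(SiMe3)2, THF, 0 °C → rt
Reagents that add atoms: methyltriphenylphosphonium bromide, C[P+](c1ccccc1)(c1ccccc1)c1ccccc1.[Br-]
Why: Wittig methylenation of the non-enolisable aldehyde should give the vinyl group whose terminal carbon becomes ring-A C6 (the descriptor changes to R only through the priority rules).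

Step 14
Reactants: 19 tert-butyl{[(2R)-2-ethenyl-2,6-dimethylhept-5-en-1-yl]oxy}dimethylsilane
Product: 20 (2R)-2-ethenyl-2,6-dimethylhept-5-en-1-ol
Conditions: Bu4NF, THF, rt
Reagents that add atoms: none
Why: Fluoride cleavage of the silyl ether should free the neopentyl alcohol without affecting the alkenes.

Step 15
Reactants: 20 (2R)-2-ethenyl-2,6-dimethylhept-5-en-1-ol
Product: 21 (2R)-2-ethenyl-2,6-dimethylhept-5-enal
Conditions: Dess–Martin periodinane, NaHCO3, CH2Cl2, 0 °C → rt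
Reagents that add atoms: none
Why: Dess–Martin oxidation should give the aldehyde, which has no α-hydrogen and therefore cannot epimerise.

Step 16
Reactants: 14 (3R,5aR,6R,7S,9aR)-6-(2-iodoethyl)-2,2,5a,7-tetramethyl-3,7-bis(triethylsilyloxy)decahydro-1-benzoxepine; 21 (2R)-2-ethenyl-2,6-dimethylhept-5-enal
Product: 23 (4R)-4-ethenyl-4,8-dimethyl-1-[(3R,5aR,6R,7S,9aR)-2,2,5a,7-tetramethyl-3,7-bis(triethylsilyloxy)decahydro-1-benzoxepin-6-yl]non-7-en-3-ol (both C3 epimers), via alkyllithium 22 (not isolated)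
Conditions: t-BuLi (2.1 equiv), Et2O–pentane, −78 °C; then 21, −78 → −20 °C; aq. NH4Cl
Reagents that add atoms: none
Why: Iodine–lithium exchange should give the primary alkyllithium, which adds 1,2 to the non-enolisable aldehyde; the new carbinol centre forms as a mixture that step 17 erases.

Step 17
Reactants: 23 (4R)-4-ethenyl-4,8-dimethyl-1-[(3R,5aR,6R,7S,9aR)-2,2,5a,7-tetramethyl-3,7-bis(triethylsilyloxy)decahydro-1-benzoxepin-6-yl]non-7-en-3-ol
Product: 24 (4R)-4-ethenyl-4,8-dimethyl-1-[(3R,5aR,6R,7S,9aR)-2,2,5a,7-tetramethyl-3,7-bis(triethylsilyloxy)decahydro-1-benzoxepin-6-yl]non-7-en-3-one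
Conditions: Dess–Martin periodinane, NaHCO3, CH2Cl2, rt
Reagents that add atoms: none
Why: Dess–Martin oxidation of the hindered secondary alcohol should give the ketone whose carbonyl carbon becomes ring-A C3.

Step 18
Reactants: 24 (4R)-4-ethenyl-4,8-dimethyl-1-[(3R,5aR,6R,7S,9aR)-2,2,5a,7-tetramethyl-3,7-bis(triethylsilyloxy)decahydro-1-benzoxepin-6-yl]non-7-en-3-one; 25 S-ethyl propanethioate
Product: 28 S-ethyl (4R)-4-ethenyl-2,4,8-trimethyl-3-{2-[(3R,5aR,6R,7S,9aR)-2,2,5a,7-tetramethyl-3,7-bis(triethylsilyloxy)decahydro-1-benzoxepin-6-yl]ethyl}-3-(trimethylsilyloxy)non-7-enethioate (mixture at C2 and C3), via lithium enolate 26 (not isolated), via lithium aldolate 27 (not isolated)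
Conditions: LiN(iPr)2, THF, −78 °C; 25; then 24, −78 °C; then Me3SiCl, −78 → −20 °C
Reagents that add atoms: chlorotrimethylsilane, C[Si](C)(C)Cl
Why: Aldol addition of the thiol ester enolate to the ketone with in-situ O-silylation of the aldolate should block retro-aldol and β-lactone formation; the two new stereocentres form unselectively and are both removed in step 19.

Step 19
Reactants: 28 S-ethyl (4R)-4-ethenyl-2,4,8-trimethyl-3-{2-[(3R,5aR,6R,7S,9aR)-2,2,5a,7-tetramethyl-3,7-bis(triethylsilyloxy)decahydro-1-benzoxepin-6-yl]ethyl}-3-(trimethylsilyloxy)non-7-enethioate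
Product: 31 (4R)-2,4-dimethyl-4-(4-methylpent-3-en-1-yl)-3-{2-[(3R,5aR,6R,7S,9aR)-2,2,5a,7-tetramethyl-3,7-bis(triethylsilyloxy)decahydro-1-benzoxepin-6-yl]ethyl}cyclohex-2-en-1-one, via alkylborane 29 (not isolated), via silyloxy ketone 30 (not isolated)
Conditions: 9-borabicyclo[3.3.1]nonane (9-BBN-H, 1.3 equiv), THF, 0 °C → rt; then Pd2(dba)3 (5 mol %), P(2-furyl)3 (20 mol %), Cu(O2C-2-thienyl) (CuTC, 1.5 equiv), Cs2CO3 (1.5 equiv), THF, 50 °C; then DBU (2 equiv), 50 °C
Reagents that add atoms: none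
Why: 9-BBN-H should add anti-Markovnikov to the vinyl group on the quaternary carbon only, making ring-A C6 a B-alkyl nucleophile; zerovalent palladium, helped by the monovalent copper carboxylate, then inserts into the acyl–S bond, the alkyl group is passed from boron within the same molecule, and reductive elimination from the seven-membered acyl(alkyl)palladacycle forms the C1–C6 bond. The closest known reaction types are the copper-mediated, palladium-catalysed ketone synthesis from thiol esters and B-alkyl-9-BBN reagents (Liebeskind–Srogl type) and the one-pot hydroboration/intramolecular B-alkyl Suzuki cyclisation. Ring A closes in the 6-exo-trig sense at the acyl carbon, with all six ring atoms supplied by the chain and the carbonyl oxygen left exocyclic. No stereocentre is created: the quaternary centre is carried through untouched, and the two aldol centres are erased when DBU removes trimethylsilanol (E1cB) to give the tetrasubstituted enone, whose geometry the ring fixes. The step needs chemoselective hydroboration, secured by the large rate gap between a terminal vinyl group and a trisubstituted alkene towards 9-BBN-H, and coupling ahead of β-hydride elimination or early elimination, secured by the intramolecular alkyl transfer and by holding the tertiary oxygen as a silyl ether that leaves only once the ketone is in place.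

Step 20
Reactants: 31 (4R)-2,4-dimethyl-4-(4-methylpent-3-en-1-yl)-3-{2-[(3R,5aR,6R,7S,9aR)-2,2,5a,7-tetramethyl-3,7-bis(triethylsilyloxy)decahydro-1-benzoxepin-6-yl]ethyl}cyclohex-2-en-1-one
Product: 32 (1S,4R)-2,4-dimethyl-4-(4-methylpent-3-en-1-yl)-3-{2-[(3R,5aR,6R,7S,9aR)-2,2,5a,7-tetramethyl-3,7-bis(triethylsilyloxy)decahydro-1-benzoxepin-6-yl]ethyl}cyclohex-2-en-1-ol
Conditions: (R)-Me-CBS oxazaborolidine [(R)-1-methyl-3,3-diphenyltetrahydro-1H,3H-pyrrolo[1,2-c][1,3,2]oxazaborole, 0.5 equiv], catecholborane, toluene, −78 °C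
Reagents that add atoms: none
Why: In this Corey–Bakshi–Shibata reduction the (R)-oxazaborolidine should bind the ketone with the alkenyl flank as the large and the ring CH2 as the small group and deliver hydride to the face that gives the (S)-allylic alcohol, under reagent control and independent of the remote quaternary centre.

Step 21
Reactants: 32 (1S,4R)-2,4-dimethyl-4-(4-methylpent-3-en-1-yl)-3-{2-[(3R,5aR,6R,7S,9aR)-2,2,5a,7-tetramethyl-3,7-bis(triethylsilyloxy)decahydro-1-benzoxepin-6-yl]ethyl}cyclohex-2-en-1-ol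
Product: 33 (3R,5aR,6R,7S,9aR)-6-{2-[(3S,6R)-3-hydroxy-2,6-dimethyl-6-(4-methylpent-3-en-1-yl)cyclohex-1-en-1-yl]ethyl}-2,2,5a,7-tetramethyldecahydro-1-benzoxepine-3,7-diol (target)
Conditions: Bu4NF, THF, rt → 40 °C
Reagents that add atoms: none
Why: Fluoride cleavage of both triethylsilyl ethers under non-acidic conditions should spare the ionisable allylic alcohol and give the target.

**Compound list**
1 | geranyl bromide, (2E)-1-bromo-3,7-dimethylocta-2,6-diene | CC(C)=CCC/C(C)=C/CBr | starting material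
2 | N-methoxy-N-methylacetamide | CC(=O)N(C)OC | starting material
3 | lithium enolate of N-methoxy-N-methylacetamide | C=C([O-])N(C)OC.[Li+] | intermediate (not isolated)
4 | (4E)-N-methoxy-N,5,9-trimethyldeca-4,8-dienamide | CON(C)C(=O)CC/C=C(\C)CCC=C(C)C | intermediate
5 | (4R,5R,8R)-4,5:8,9-diepoxy-N-methoxy-N,5,9-trimethyldecanamide | CON(C)C(=O)CC[C@H]1O[C@]1(C)CC[C@H]1OC1(C)C | intermediate
6 | (6R,7R,10R)-6,7:10,11-diepoxy-7,11-dimethyldodec-1-en-3-one | C=CC(=O)CC[C@H]1O[C@]1(C)CC[C@H]1OC1(C)C | intermediate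
7 | (4Z,8R,9R,12R)-8,9:12,13-diepoxy-9,13-dimethyl-5-(trimethylsilyloxy)tetradeca-1,4-diene | C=CC/C=C(\O[Si](C)(C)C)CC[C@H]1O[C@]1(C)CC[C@H]1OC1(C)C | intermediate
8 | (3R,5aR,6R,9aR)-6-allyl-2,2,5a-trimethyl-3-(trimethylsilyloxy)octahydro-2H-1-benzoxepin-7-one | C=CC[C@@H]1[C@@]2(C)CC[C@@H](O[Si](C)(C)C)C(C)(C)O[C@@H]2CCC1=O | intermediate (not isolated)
9 | (3R,5aR,6R,9aR)-6-allyl-3-hydroxy-2,2,5a-trimethyloctahydro-2H-1-benzoxepin-7-one | C=CC[C@@H]1[C@@]2(C)CC[C@@H](O)C(C)(C)O[C@@H]2CCC1=O | intermediate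
10 | (3R,5aR,6R,7S,9aR)-6-allyl-2,2,5a,7-tetramethyldecahydro-1-benzoxepine-3,7-diol | C=CC[C@@H]1[C@@]2(C)CC[C@@H](O)C(C)(C)O[C@@H]2CC[C@]1(C)O | intermediate
11 | (3R,5aR,6R,7S,9aR)-6-allyl-2,2,5a,7-tetramethyl-3,7-bis(triethylsilyloxy)decahydro-1-benzoxepine | C=CC[C@@H]1[C@@]2(C)CC[C@@H](O[Si](CC)(CC)CC)C(C)(C)O[C@@H]2CC[C@]1(C)O[Si](CC)(CC)CC | intermediate
12 | 2-[(3R,5aR,6R,7S,9aR)-2,2,5a,7-tetramethyl-3,7-bis(triethylsilyloxy)decahydro-1-benzoxepin-6-yl]acetaldehyde | O=CC[C@@H]1[C@@]2(C)CC[C@@H](O[Si](CC)(CC)CC)C(C)(C)O[C@@H]2CC[C@]1(C)O[Si](CC)(CC)CC | intermediate (not isolated)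
13 | 2-[(3R,5aR,6R,7S,9aR)-2,2,5a,7-tetramethyl-3,7-bis(triethylsilyloxy)decahydro-1-benzoxepin-6-yl]ethanol | OCC[C@@H]1[C@@]2(C)CC[C@@H](O[Si](CC)(CC)CC)C(C)(C)O[C@@H]2CC[C@]1(C)O[Si](CC)(CC)CC | intermediate
14 | (3R,5aR,6R,7S,9aR)-6-(2-iodoethyl)-2,2,5a,7-tetramethyl-3,7-bis(triethylsilyloxy)decahydro-1-benzoxepine | ICC[C@@H]1[C@@]2(C)CC[C@@H](O[Si](CC)(CC)CC)C(C)(C)O[C@@H]2CC[C@]1(C)O[Si](CC)(CC)CC | intermediate
15 | geraniol, (2E)-3,7-dimethylocta-2,6-dien-1-ol | CC(C)=CCC/C(C)=C/CO | starting material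
16 | (2S,3S)-2,3-epoxygeraniol | CC(C)=CCC[C@]1(C)O[C@H]1CO | intermediate
17 | tert-butyl{[(2S,3S)-3-methyl-3-(4-methylpent-3-en-1-yl)oxiran-2-yl]methoxy}dimethylsilane | CC(C)=CCC[C@]1(C)O[C@H]1CO[Si](C)(C)C(C)(C)C | intermediate
18 | (2S)-2-[(tert-butyldimethylsilyloxy)methyl]-2,6-dimethylhept-5-enal | CC(C)=CCC[C@](C)(C=O)CO[Si](C)(C)C(C)(C)C | intermediate
19 | tert-butyl{[(2R)-2-ethenyl-2,6-dimethylhept-5-en-1-yl]oxy}dimethylsilane | CC(C)=CCC[C@](C)(C=C)CO[Si](C)(C)C(C)(C)C | intermediate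
20 | (2R)-2-ethenyl-2,6-dimethylhept-5-en-1-ol | CC(C)=CCC[C@](C)(C=C)CO | intermediate
21 | (2R)-2-ethenyl-2,6-dimethylhept-5-enal | CC(C)=CCC[C@](C)(C=C)C=O | intermediate
22 | alkyllithium from 14, {2-[(3R,5aR,6R,7S,9aR)-2,2,5a,7-tetramethyl-3,7-bis(triethylsilyloxy)decahydro-1-benzoxepin-6-yl]ethyl}lithium | [Li]CC[C@@H]1[C@@]2(C)CC[C@@H](O[Si](CC)(CC)CC)C(C)(C)O[C@@H]2CC[C@]1(C)O[Si](CC)(CC)CC | intermediate (not isolated)
23 | (4R)-4-ethenyl-4,8-dimethyl-1-[(3R,5aR,6R,7S,9aR)-2,2,5a,7-tetramethyl-3,7-bis(triethylsilyloxy)decahydro-1-benzoxepin-6-yl]non-7-en-3-ol (both C3 epimers) | CC(C)=CCC[C@](C)(C=C)C(O)CC[C@@H]1[C@@]2(C)CC[C@@H](O[Si](CC)(CC)CC)C(C)(C)O[C@@H]2CC[C@]1(C)O[Si](CC)(CC)CC | intermediate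
24 | (4R)-4-ethenyl-4,8-dimethyl-1-[(3R,5aR,6R,7S,9aR)-2,2,5a,7-tetramethyl-3,7-bis(triethylsilyloxy)decahydro-1-benzoxepin-6-yl]non-7-en-3-one | CC(C)=CCC[C@](C)(C=C)C(=O)CC[C@@H]1[C@@]2(C)CC[C@@H](O[Si](CC)(CC)CC)C(C)(C)O[C@@H]2CC[C@]1(C)O[Si](CC)(CC)CC | intermediate
25 | S-ethyl propanethioate | CCC(=O)SCC | starting material
26 | lithium enolate of S-ethyl propanethioate | CC=C([O-])SCC.[Li+] | intermediate (not isolated)
27 | lithium aldolate of 24 and 26 (lithium alkoxide of the β-hydroxy thiol ester, mixture at the two new centres) | CC(C)=CCC[C@](C)(C=C)C([O-])(CC[C@@H]1[C@@]2(C)CC[C@@H](O[Si](CC)(CC)CC)C(C)(C)O[C@@H]2CC[C@]1(C)O[Si](CC)(CC)CC)C(C)C(=O)SCC.[Li+] | intermediate (not isolated)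
28 | S-ethyl (4R)-4-ethenyl-2,4,8-trimethyl-3-{2-[(3R,5aR,6R,7S,9aR)-2,2,5a,7-tetramethyl-3,7-bis(triethylsilyloxy)decahydro-1-benzoxepin-6-yl]ethyl}-3-(trimethylsilyloxy)non-7-enethioate (mixture at C2 and C3) | CC(C)=CCC[C@](C)(C=C)C(O[Si](C)(C)C)(CC[C@@H]1[C@@]2(C)CC[C@@H](O[Si](CC)(CC)CC)C(C)(C)O[C@@H]2CC[C@]1(C)O[Si](CC)(CC)CC)C(C)C(=O)SCC | intermediate
29 | B-alkyl-9-BBN from 28 (the ethenyl group of 28 turned into a 2-(9-borabicyclo[3.3.1]nonan-9-yl)ethyl group) | CC(C)=CCC[C@](C)(CCB1C2CCCC1CCC2)C(O[Si](C)(C)C)(CC[C@@H]1[C@@]2(C)CC[C@@H](O[Si](CC)(CC)CC)C(C)(C)O[C@@H]2CC[C@]1(C)O[Si](CC)(CC)CC)C(C)C(=O)SCC | intermediate (not isolated)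
30 | (4R)-2,4-dimethyl-4-(4-methylpent-3-en-1-yl)-3-{2-[(3R,5aR,6R,7S,9aR)-2,2,5a,7-tetramethyl-3,7-bis(triethylsilyloxy)decahydro-1-benzoxepin-6-yl]ethyl}-3-(trimethylsilyloxy)cyclohexan-1-one (mixture at C2 and C3) | CC(C)=CCC[C@]1(C)CCC(=O)C(C)C1(O[Si](C)(C)C)CC[C@@H]1[C@@]2(C)CC[C@@H](O[Si](CC)(CC)CC)C(C)(C)O[C@@H]2CC[C@]1(C)O[Si](CC)(CC)CC | intermediate (not isolated)
31 | (4R)-2,4-dimethyl-4-(4-methylpent-3-en-1-yl)-3-{2-[(3R,5aR,6R,7S,9aR)-2,2,5a,7-tetramethyl-3,7-bis(triethylsilyloxy)decahydro-1-benzoxepin-6-yl]ethyl}cyclohex-2-en-1-one | CC(C)=CCC[C@]1(C)CCC(=O)C(C)=C1CC[C@@H]1[C@@]2(C)CC[C@@H](O[Si](CC)(CC)CC)C(C)(C)O[C@@H]2CC[C@]1(C)O[Si](CC)(CC)CC | intermediate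
32 | (1S,4R)-2,4-dimethyl-4-(4-methylpent-3-en-1-yl)-3-{2-[(3R,5aR,6R,7S,9aR)-2,2,5a,7-tetramethyl-3,7-bis(triethylsilyloxy)decahydro-1-benzoxepin-6-yl]ethyl}cyclohex-2-en-1-ol | CC(C)=CCC[C@]1(C)CC[C@H](O)C(C)=C1CC[C@@H]1[C@@]2(C)CC[C@@H](O[Si](CC)(CC)CC)C(C)(C)O[C@@H]2CC[C@]1(C)O[Si](CC)(CC)CC | intermediate
33 | (3R,5aR,6R,7S,9aR)-6-{2-[(3S,6R)-3-hydroxy-2,6-dimethyl-6-(4-methylpent-3-en-1-yl)cyclohex-1-en-1-yl]ethyl}-2,2,5a,7-tetramethyldecahydro-1-benzoxepine-3,7-diol | CC(C)=CCC[C@]1(C)CC[C@H](O)C(C)=C1CC[C@@H]1[C@@]2(C)CC[C@@H](O)C(C)(C)O[C@@H]2CC[C@]1(C)O | target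

**Step count and risks**

Total step count: 21 steps. Longest linear sequence: 15 steps (steps 1–9, then 16–21); the geraniol branch (steps 10–15) joins at step 16.

The three steps most likely to fail:

1. Step 19 (ring closure). The hindered thiol ester may insert palladium slowly, the alkylpalladium may lose a β-hydride, or the carbonate base may remove silanol before the ring is closed, which would leave an acyclic unsaturated thiol ester of the wrong geometry. The fallback replaces boron by zinc and needs no base. It sets out from 28: hydroboration with 9-BBN-H and oxidation with NaBO3 should give the primary alcohol S-ethyl (4R)-4-(2-hydroxyethyl)-2,4,8-trimethyl-3-{2-[benzoxepinyl]ethyl}-3-(trimethylsilyloxy)non-7-enethioate F1. Treatment with I2, PPh3 and imidazole should give the corresponding primary iodide F2. Zinc dust in THF–N,N-dimethylacetamide should insert to give the alkylzinc iodide F3, which with PdCl2(PPh3)2 undergoes the Fukuyama thiol ester–organozinc ketone synthesis within the molecule. This returns to the route at 30, which DBU converts into 31 as in step 19.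

2. Step 18 (aldol on the α-quaternary ketone). The lithium enolate may deprotonate the ketone instead of adding to it, or the aldolate may revert before it is silylated. The fallback uses a non-basic samarium enolate. It sets out from 24: a Reformatsky reaction with S-ethyl 2-bromopropanethioate and SmI2 (divalent samarium) in THF at −78 °C should give the free β-hydroxy thiol ester S-ethyl (4R)-4-ethenyl-3-hydroxy-2,4,8-trimethyl-3-{2-[benzoxepinyl]ethyl}non-7-enethioate F4. Silylation with Me3SiOTf and 2,6-lutidine returns to the route at 28.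

3. Step 5 (epoxide cascade). The cascade may stop after the oxepane has formed, by loss of a proton from the tertiary cation instead of C–C bond formation, or the enol silane may be protodesilylated before it can close the carbocycle. The fallback uses a more electron-rich terminator that is made without the cuprate step. It sets out from 5: allylmagnesium bromide should give the β,γ-unsaturated ketone (7R,8R,11R)-7,8:11,12-diepoxy-8,12-dimethyltridec-1-en-4-one F5. Soft enolisation with Me3SiOTf and Et3N should give the 2-silyloxy diene (3Z,7R,8R,11R)-7,8:11,12-diepoxy-8,12-dimethyl-4-(trimethylsilyloxy)trideca-1,3-diene F6. Its α-carbon should close the same cascade (Me3SiOTf, then mildly acidic methanol) to the 6-ethenyl hydroxy ketone (3R,5aR,6R,9aR)-6-ethenyl-3-hydroxy-2,2,5a-trimethyloctahydro-2H-1-benzoxepin-7-one F7. MeMgBr should give the diol (3R,5aR,6R,7S,9aR)-6-ethenyl-2,2,5a,7-tetramethyldecahydro-1-benzoxepine-3,7-diol F8, and Et3SiOTf its bis(triethylsilyl) ether F9. Hydroboration of the vinyl group with 9-BBN-H followed by iodinolysis (I2, NaOMe) returns to the route at 14.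

**Further compounds**
F1 | step 19 | S-ethyl (4R)-4-(2-hydroxyethyl)-2,4,8-trimethyl-3-{2-[(3R,5aR,6R,7S,9aR)-2,2,5a,7-tetramethyl-3,7-bis(triethylsilyloxy)decahydro-1-benzoxepin-6-yl]ethyl}-3-(trimethylsilyloxy)non-7-enethioate | CC(C)=CCC[C@](C)(CCO)C(O[Si](C)(C)C)(CC[C@@H]1[C@@]2(C)CC[C@@H](O[Si](CC)(CC)CC)C(C)(C)O[C@@H]2CC[C@]1(C)O[Si](CC)(CC)CC)C(C)C(=O)SCC
F2 | step 19 | S-ethyl (4R)-4-(2-iodoethyl)-2,4,8-trimethyl-3-{2-[(3R,5aR,6R,7S,9aR)-2,2,5a,7-tetramethyl-3,7-bis(triethylsilyloxy)decahydro-1-benzoxepin-6-yl]ethyl}-3-(trimethylsilyloxy)non-7-enethioate | CC(C)=CCC[C@](C)(CCI)C(O[Si](C)(C)C)(CC[C@@H]1[C@@]2(C)CC[C@@H](O[Si](CC)(CC)CC)C(C)(C)O[C@@H]2CC[C@]1(C)O[Si](CC)(CC)CC)C(C)C(=O)SCC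
F3 | step 19 | alkylzinc iodide from F2 (iodine replaced by ZnI) | CC(C)=CCC[C@](C)(CC[Zn]I)C(O[Si](C)(C)C)(CC[C@@H]1[C@@]2(C)CC[C@@H](O[Si](CC)(CC)CC)C(C)(C)O[C@@H]2CC[C@]1(C)O[Si](CC)(CC)CC)C(C)C(=O)SCC
F4 | step 18 | S-ethyl (4R)-4-ethenyl-3-hydroxy-2,4,8-trimethyl-3-{2-[(3R,5aR,6R,7S,9aR)-2,2,5a,7-tetramethyl-3,7-bis(triethylsilyloxy)decahydro-1-benzoxepin-6-yl]ethyl}non-7-enethioate | CC(C)=CCC[C@](C)(C=C)C(O)(CC[C@@H]1[C@@]2(C)CC[C@@H](O[Si](CC)(CC)CC)C(C)(C)O[C@@H]2CC[C@]1(C)O[Si](CC)(CC)CC)C(C)C(=O)SCC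
F5 | step 5 | (7R,8R,11R)-7,8:11,12-diepoxy-8,12-dimethyltridec-1-en-4-one | C=CCC(=O)CC[C@H]1O[C@]1(C)CC[C@H]1OC1(C)C
F6 | step 5 | (3Z,7R,8R,11R)-7,8:11,12-diepoxy-8,12-dimethyl-4-(trimethylsilyloxy)trideca-1,3-diene | C=C/C=C(\O[Si](C)(C)C)CC[C@H]1O[C@]1(C)CC[C@H]1OC1(C)C
F7 | step 5 | (3R,5aR,6R,9aR)-6-ethenyl-3-hydroxy-2,2,5a-trimethyloctahydro-2H-1-benzoxepin-7-one | C=C[C@@H]1[C@@]2(C)CC[C@@H](O)C(C)(C)O[C@@H]2CCC1=O
F8 | step 5 | (3R,5aR,6R,7S,9aR)-6-ethenyl-2,2,5a,7-tetramethyldecahydro-1-benzoxepine-3,7-diol | C=C[C@@H]1[C@@]2(C)CC[C@@H](O)C(C)(C)O[C@@H]2CC[C@]1(C)O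
F9 | step 5 | (3R,5aR,6R,7S,9aR)-6-ethenyl-2,2,5a,7-tetramethyl-3,7-bis(triethylsilyloxy)decahydro-1-benzoxepine | C=C[C@@H]1[C@@]2(C)CC[C@@H](O[Si](CC)(CC)CC)C(C)(C)O[C@@H]2CC[C@]1(C)O[Si](CC)(CC)CC
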